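Readings and results stem from a simulated flask for substances that don't exist, noise included.

The ratio I follow in this flask is κ, the first-order loss constant of E over that of D, taken as constant. It is the selectivity factor of a consecutive reaction, and dividing one rate by the other takes time out of the reckoning.

| flask | D | Q | Z | remark | time |
|---|---|---|---|---|---|
| theta | 0.089 M | 3.4 mM (held) | 0.2 mol% | the very flask that is asked about, followed so far |  |
| zeta | 0.060 M | 3.4 mM (held) | 0.2 mol% | run made earlier |  |
| flask | 0.089 M | 3.4 mM (held) | 0.2 mol% |  | 40 h |

| run | time / h | E / % | D / % |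
|---|---|---|---|
| theta | 1.00 | 16 | 90 |
| theta | 2.00 | 23 | 71 |
| theta | 3.00 | 27 | 58 |
| theta | 4.00 | 28 | 50 |
| theta | 6.00 | 28 | 35 |
| theta | 10.0 | 18 | 16 |
| theta | 15.0 | 5 | 6 |
| zeta | 1.00 | 8 | 90 |
| zeta | 2.00 | 18 | 79 |
| zeta | 3.00 | 20 | 67 |
| zeta | 4.00 | 23 | 59 |
| zeta | 6.00 | 22 | 42 |
| zeta | 10.0 | 16 | 24 |
| zeta | 15.0 | 9 | 14 |

(each reading ± 1.5 percentage points)

- at the start none of Q is in solution

1. the moment within 40 h at which there is most E
2. the amount of E, in percent of the D charged, at that time

In theta, which is this flask followed so far, E reads 28% at 4.00 h and 28% at 6.00 h. Where E stands still its making equals its loss, so D over E there is the loss ratio κ, and the means of these readings give 1.52. Followed against D instead of time, E peaks at the fraction κ^(−κ/(κ−1)) of the charge, so I reckon 29.4%, with D at κ times that, 44.7%. The D readings of theta pass that fraction at about 4.63 h.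

The forecast gives 28.5% at 4.8 h, saying that “the peak lies between the last two”.

The flask gives 28.7% at 4.55 h, with D at 45.5%.

    L + E → G (k = 110 /M/h)
    D + L + Z → Z + E (k = 3.90 × 10⁵ /M²/h)
    Q ⇌ L, rate k3*(csat - [L]) (kL = 18.0 /h)

The height of E stays this low because L also turns E into G: the same run without that step reaches >99.9% instead of 28.7%. L multiplies both steps, so it cancels from κ, while Z stands in the D step and not in the E step, so at a fixed charge of D κ goes inversely with Z. A neighbour flask, charged with 0.08 mol% of Z and otherwise as this flask, therefore has a reckoned κ of 3.79 and a reckoned peak of 16.4%; simulated, that neighbour gives 15.9%.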